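## Retrosynthetic overview

- **Enabling feature.** The target is a [7.7]paracyclophane: rings A and B are joined by two C1–C7 bridges. The two halves (ring, bridge, C8–C11 arm) are identical except for one chlorine at C11 (CH2Cl on arm a, CHCl2 on arm b). Each C7 is a benzylic methine flanked by two ring oxygens, so it can be built as an allylic centre whose olefinic neighbour is C6.
- **Key disconnection.** Head-to-tail olefin-metathesis cyclodimerisation of one diene monomer makes both C5=C6 bonds. The second of them, C5a–C6a, closes the 22-membered ring, the only ring formed in the route (rings A and B are bought). Hydrogenation follows.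
- **After the skeleton.** The two arm termini are differentiated from a C2-symmetric diol (one CH2OH to CHO to CHCl2, the other to CH2Cl). Then come the C1 carbamates and the free phenols.
- **Monomer.** Ar–C7 comes from a copper-mediated anti-SN2′ arylation of an (S,Z)-allylic picolinate, which sets C7 and leaves the propenyl carbon C6. C1/C2 come from a catalytic asymmetric (Z)-crotylboration of 3,5-bis(methoxymethoxy)benzaldehyde. C4–C5 comes from hydroboration/B-alkyl Suzuki coupling with vinyl bromide.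

Key step: step 9

**Numbering used.** Bridge carbons run C1 (carbinol/carbamate carbon) to C7 (arm-bearing benzylic carbon); arm carbons are C8–C11. Ring A is bonded to C7a and C1b, ring B to C7b and C1a. Bridge a ends at the C7 that carries the 4-chlorobutyl arm in the target.

**Assumption.** The cyclodimer 18 is C2-symmetric, so its two C5–C6 bonds are equivalent; the one formed second, which closes the ring, is designated C5a–C6a. The two remote CH2OH groups of 20 are taken to react independently, so step 11 is a statistical mono-oxidation run with recycling.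

## Route

Step 1
Reactants: 1 3,5-dihydroxybenzaldehyde
Product: 2 3,5-bis(methoxymethoxy)benzaldehyde
Conditions: MOMCl, iPr2NEt, CH2Cl2, 0 °C → rt
Reagents that add atoms: chloromethyl methyl ether (MOMCl), COCCl
Why: Base-mediated O-alkylation (MOM protection) of both phenols; the MOM groups later direct lithiation to the ring carbon between them and are removable with acid at the end.

Step 2
Reactants: 2 3,5-bis(methoxymethoxy)benzaldehyde
Product: 4 (1R,2S)-1-[3,5-bis(methoxymethoxy)phenyl]-2-methylbut-3-en-1-ol, via borate ester 3 (not isolated)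
Conditions: (Z)-crotylboronic acid pinacol ester, (R)-TRIP [(R)-3,3′-bis(2,4,6-triisopropylphenyl)-1,1′-binaphthyl-2,2′-diyl hydrogen phosphate] (5 mol %), 4 Å MS, toluene, −30 °C; aqueous work-up
Reagents that add atoms: (Z)-crotylboronic acid pinacol ester, C/C=C\CB1OC(C)(C)C(C)(C)O1
Why: Chiral phosphoric acid-catalysed asymmetric crotylboration through a closed chair transition state: the (Z)-crotyl geometry sets the C1/C2 syn relationship and the (R)-catalyst is expected to direct attack to the Re face of the aldehyde, giving C1 (R) and C2 (S).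

Step 3
Reactants: 4 (1R,2S)-1-[3,5-bis(methoxymethoxy)phenyl]-2-methylbut-3-en-1-ol
Product: 5 tert-butyl{[(1R,2S)-1-[3,5-bis(methoxymethoxy)phenyl]-2-methylbut-3-en-1-yl]oxy}dimethylsilane
Conditions: TBSCl, imidazole, DMF, rt → 40 °C
Reagents that add atoms: tert-butyldimethylsilyl chloride (TBSCl), CC(C)(C)[Si](C)(C)Cl
Why: Silylation of the secondary benzylic alcohol; the TBS ether should survive organolithium, metathesis and hydrogenation conditions and is cleaved by fluoride in step 14.

Step 4
Reactants: 5 tert-butyl{[(1R,2S)-1-[3,5-bis(methoxymethoxy)phenyl]-2-methylbut-3-en-1-yl]oxy}dimethylsilane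
Product: 7 tert-butyl{[(1R,2S)-1-[3,5-bis(methoxymethoxy)phenyl]-2-methylhex-5-en-1-yl]oxy}dimethylsilane, via B-alkyl-9-BBN 6 (not isolated)
Conditions: 9-BBN, THF, 0 °C → rt; then vinyl bromide, Pd(dppf)Cl2 (5 mol %), 3 M NaOH aq, THF, 50 °C
Reagents that add atoms: vinyl bromide, C=CBr
Why: Anti-Markovnikov hydroboration of the only alkene followed by B-alkyl Suzuki–Miyaura coupling with vinyl bromide forms the C4–C5 bond and delivers the butenyl terminus (C5=CH2) in one flask without touching C1 or C2.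

Step 5
Reactants: 8 (S)-but-3-yn-2-ol; 9 benzyl 4-bromobutyl ether
Product: 11 (S)-8-(benzyloxy)oct-3-yn-2-ol, via dilithio alkynolate 10 (not isolated)
Conditions: n-BuLi (2.1 equiv), THF/DMPU, −78 → −20 °C; then 9, −20 °C → rt; aqueous NH4Cl
Reagents that add atoms: none
Why: C-Alkylation of the acetylide terminus of the O,C-dianion (SN2 at the primary bromide); the carbinol stereocentre of 8 is not involved.

Step 6
Reactants: 11 (S)-8-(benzyloxy)oct-3-yn-2-ol
Product: 12 (2S,3Z)-8-(benzyloxy)oct-3-en-2-ol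
Conditions: H2 (1 atm), Pd/CaCO3 poisoned with Pb(OAc)2 (Lindlar catalyst), quinoline, EtOAc, rt
Reagents that add atoms: none
Why: Lindlar semihydrogenation (syn addition of H2) gives the Z-alkene needed for clean 1,3-chirality transfer; the benzyl ether and the carbinol centre are untouched.

Step 7
Reactants: 12 (2S,3Z)-8-(benzyloxy)oct-3-en-2-ol
Product: 13 (2S,3Z)-8-(benzyloxy)oct-3-en-2-yl pyridine-2-carboxylate
Conditions: picolinic acid, DCC, DMAP (cat.), CH2Cl2, rt
Reagents that add atoms: picolinic acid, OC(=O)c1ccccn1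
Why: Steglich esterification installs the picolinoxy leaving group, which chelates magnesium and enforces anti-SN2′ substitution.

Step 8
Reactants: 7 tert-butyl{[(1R,2S)-1-[3,5-bis(methoxymethoxy)phenyl]-2-methylhex-5-en-1-yl]oxy}dimethylsilane; 13 (2S,3Z)-8-(benzyloxy)oct-3-en-2-yl pyridine-2-carboxylate
Product: 16 tert-butyl{[(1R,2S)-1-{4-[(2E,4R)-8-(benzyloxy)oct-2-en-4-yl]-3,5-bis(methoxymethoxy)phenyl}-2-methylhex-5-en-1-yl]oxy}dimethylsilane, via aryllithium 14 (not isolated), via arylmagnesium bromide 15 (not isolated)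
Conditions: 7 (2 equiv), n-BuLi, THF, 0 °C; MgBr2·OEt2, −20 °C; CuBr·SMe2 (1 equiv), −40 °C; then 13 (1 equiv), −40 → 0 °C; aqueous NH4Cl; excess 7 recovered
Reagents that add atoms: none
Why: Directed ortho-lithiation at the ring carbon flanked by both OMOM groups, transmetalation and copper-mediated anti-SN2′ allylic substitution of the picolinate: with the Z-olefin, allylic 1,3-strain fixes the reactive conformer, the aryl group adds to the γ-carbon anti to the leaving group, and the (S)-carbinol chirality is transferred to C7 (R at this stage by priority, the configuration of the target) with formation of the E-propenyl group whose inner carbon is C6.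

Step 9
Reactants: 16 tert-butyl{[(1R,2S)-1-{4-[(2E,4R)-8-(benzyloxy)oct-2-en-4-yl]-3,5-bis(methoxymethoxy)phenyl}-2-methylhex-5-en-1-yl]oxy}dimethylsilane (two molecules)
Product: 18 C2-symmetric (E,E)-[7.7]paracyclophane diene (each bridge C1H(OTBS)–C2H(CH3)–C3H2–C4H2–C5H=C6H–C7H[(CH2)4OBn]; OMOM on both ring carbons flanking each C7; C1 R; C2 S; C7 R), via acyclic head-to-tail dimer 17 (not isolated)
Conditions: second-generation Grubbs catalyst RuCl2(=CHPh)(H2IMes)(PCy3) (10 mol %), 1,4-benzoquinone (20 mol %), toluene (0.01 M), 60 °C, argon sparge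
Reagents that add atoms: none
Why: Olefin metathesis through ruthenium alkylidene/ruthenacyclobutane intermediates: the catalyst loads onto the unhindered butenyl terminus (C5) of one molecule of 16 and cross-metathesises with the propenyl carbon C6 of a second molecule (propene lost) to give the acyclic head-to-tail dimer 17, whose remaining butenyl/propenyl pair then forms the second C5=C6 bond (propene lost again). The closest known reaction type is the head-to-tail cross-metathesis/ring-closing-metathesis cyclodimerisation of arene-bridged dienes to [7.7]paracyclophane dienes. The ring closed is the 22-membered carbocycle, by macrocyclic ring-closing olefin metathesis between C5a and C6a; the C5b=C6b bond is made in the same operation and the two are symmetry-equivalent in the product. No stereocentre is created: C1, C2 and C7 are not touched, and both new olefins should be E under thermodynamic control (the geometry is erased in step 10). The step needs head-to-tail over head-to-head pairing, cyclic dimer over oligomer, and no double-bond migration toward C7. Pairing is secured because C6=C6 union of two hindered α-branched olefins is slow while every C5=C5 homocoupling is reversible, so material funnels to the strain-free [7.7] ring; closure within one molecule is impossible because it would give a [7]paracyclophane; dilution and propene removal favour the cyclodimer and 1,4-benzoquinone suppresses ruthenium hydride isomerisation.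

Step 10
Reactants: 18 C2-symmetric (E,E)-[7.7]paracyclophane diene
Product: 20 C2-symmetric saturated [7.7]paracyclophane diol (both arms (CH2)4OH; C1 OTBS; four OMOM; C1 R; C2 S; C7 S), via saturated bis(benzyl ether) 19 (not isolated)
Conditions: H2 (1 atm), PtO2, EtOAc, rt; filter; then H2 (1 atm), Pd(OH)2/C, EtOAc/EtOH, rt
Reagents that add atoms: none
Why: Catalytic hydrogenation over platinum saturates both disubstituted olefins with little tendency to migrate the double bond toward the benzylic C7, and palladium-catalysed hydrogenolysis then removes both benzyl ethers; aryl MOM ethers and benzylic silyl ethers are expected to survive and no stereocentre is affected.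

Step 11
Reactants: 20 C2-symmetric saturated [7.7]paracyclophane diol
Product: 21 hydroxy aldehyde (arm a (CH2)4OH; arm b (CH2)3CHO; otherwise as 20)
Conditions: TEMPO (10 mol %), PhI(OAc)2 (1.0 equiv), CH2Cl2, 0 °C → rt; recovered 20 and over-oxidised dialdehyde (returned to 20 with NaBH4) are recycled
Reagents that add atoms: none
Why: Oxoammonium (TEMPO) oxidation of a primary alcohol to the aldehyde; the two CH2OH groups are homotopic and remote, so one equivalent of oxidant should give the mono-aldehyde as the main component of a statistical mixture whose other components are returned to 20.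

Step 12
Reactants: 21 hydroxy aldehyde
Product: 23 dichloride alcohol (arm a (CH2)4OH; arm b (CH2)3CHCl2; otherwise as 20), via hydrazone 22 (not isolated)
Conditions: N2H4·H2O, MeOH, rt, concentrate; then CuCl2 (6 equiv), Et3N (3 equiv), MeOH, 0 °C → rt
Reagents that add atoms: copper dichloride, Cl[Cu]Cl
Why: Condensation to the N-unsubstituted hydrazone followed by copper dichloride oxidation (diazoalkane formation, chlorine transfer from CuCl2 and loss of N2) converts CHO into CHCl2 under non-acidic conditions that tolerate the free CH2OH, MOM and TBS groups.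

Step 13
Reactants: 23 dichloride alcohol
Product: 24 fully protected chloro/dichloro macrocycle (arm a (CH2)4Cl; arm b (CH2)3CHCl2; C1 OTBS; four OMOM)
Conditions: PPh3, N-chlorosuccinimide, CH2Cl2, 0 °C → rt
Reagents that add atoms: N-chlorosuccinimide, ClN1C(=O)CCC1=O
Why: Appel-type deoxychlorination (alkoxyphosphonium, SN2 by chloride) of the remaining primary alcohol; the gem-dichloride and the protecting groups are inert.

Step 14
Reactants: 24 fully protected chloro/dichloro macrocycle
Product: 25 C1a,C1b-diol (arms as in 24; four OMOM)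
Conditions: HF·pyridine, pyridine/THF, 0 °C → rt
Reagents that add atoms: none
Why: Fluoride-mediated desilylation of both benzylic TBS ethers; buffered HF·pyridine should leave the aryl MOM ethers and the alkyl chlorides untouched and does not affect C1.

Step 15
Reactants: 25 C1a,C1b-diol
Product: 27 bis(carbamate) tetrakis(MOM ether), via bis(N-trichloroacetylcarbamate) 26 (not isolated)
Conditions: Cl3CC(O)NCO, CH2Cl2, 0 °C; then K2CO3, MeOH, rt
Reagents that add atoms: trichloroacetyl isocyanate, O=C=NC(=O)C(Cl)(Cl)Cl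
Why: Carbamoylation by addition of both secondary alcohols to trichloroacetyl isocyanate, then mild methanolysis of the N-trichloroacetyl groups, gives the primary carbamates with retention at C1.

Step 16
Reactants: 27 bis(carbamate) tetrakis(MOM ether)
Product: 28 CNP0310589.1 (target)
Conditions: HCl (1.25 M in MeOH), THF, rt → 40 °C
Reagents that add atoms: none
Why: Acid-catalysed acetal exchange removes the four aryl MOM groups; the benzylic carbamates sit meta to both ring oxygens, so C1 is not activated towards ionisation and should survive, as should the alkyl chlorides.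

## Compound list

1 | 3,5-dihydroxybenzaldehyde | O=Cc1cc(O)cc(O)c1 | starting material
2 | 3,5-bis(methoxymethoxy)benzaldehyde | O=Cc1cc(OCOC)cc(OCOC)c1 | intermediate
3 | borate ester of 4 (2-{[(1R,2S)-1-[3,5-bis(methoxymethoxy)phenyl]-2-methylbut-3-en-1-yl]oxy}-4,4,5,5-tetramethyl-1,3,2-dioxaborolane) | COCOc1cc(OCOC)cc(c1)[C@H](OB1OC(C)(C)C(C)(C)O1)[C@@H](C)C=C | intermediate (not isolated)
4 | (1R,2S)-1-[3,5-bis(methoxymethoxy)phenyl]-2-methylbut-3-en-1-ol | COCOc1cc(OCOC)cc(c1)[C@H](O)[C@@H](C)C=C | intermediate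
5 | tert-butyl{[(1R,2S)-1-[3,5-bis(methoxymethoxy)phenyl]-2-methylbut-3-en-1-yl]oxy}dimethylsilane | COCOc1cc(OCOC)cc(c1)[C@H](O[Si](C)(C)C(C)(C)C)[C@@H](C)C=C | intermediate
6 | 9-{(3S,4R)-4-[3,5-bis(methoxymethoxy)phenyl]-4-[(tert-butyldimethylsilyl)oxy]-3-methylbutyl}-9-borabicyclo[3.3.1]nonane | COCOc1cc(OCOC)cc(c1)[C@H](O[Si](C)(C)C(C)(C)C)[C@@H](C)CCB1C2CCCC1CCC2 | intermediate (not isolated)
7 | tert-butyl{[(1R,2S)-1-[3,5-bis(methoxymethoxy)phenyl]-2-methylhex-5-en-1-yl]oxy}dimethylsilane | COCOc1cc(OCOC)cc(c1)[C@H](O[Si](C)(C)C(C)(C)C)[C@@H](C)CCC=C | intermediate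
8 | (S)-but-3-yn-2-ol | C[C@H](O)C#C | starting material
9 | benzyl 4-bromobutyl ether | BrCCCCOCc1ccccc1 | starting material
10 | O,C-dilithio derivative of (S)-but-3-yn-2-ol | [Li]C#C[C@H](C)O[Li] | intermediate (not isolated)
11 | (S)-8-(benzyloxy)oct-3-yn-2-ol | C[C@H](O)C#CCCCCOCc1ccccc1 | intermediate
12 | (2S,3Z)-8-(benzyloxy)oct-3-en-2-ol | C[C@H](O)/C=C\CCCCOCc1ccccc1 | intermediate
13 | (2S,3Z)-8-(benzyloxy)oct-3-en-2-yl pyridine-2-carboxylate | C[C@H](OC(=O)c1ccccn1)/C=C\CCCCOCc1ccccc1 | intermediate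
14 | {4-[(1R,2S)-1-(tert-butyldimethylsilyloxy)-2-methylhex-5-en-1-yl]-2,6-bis(methoxymethoxy)phenyl}lithium | [Li]c1c(OCOC)cc(cc1OCOC)[C@H](O[Si](C)(C)C(C)(C)C)[C@@H](C)CCC=C | intermediate (not isolated)
15 | {4-[(1R,2S)-1-(tert-butyldimethylsilyloxy)-2-methylhex-5-en-1-yl]-2,6-bis(methoxymethoxy)phenyl}magnesium bromide | Br[Mg]c1c(OCOC)cc(cc1OCOC)[C@H](O[Si](C)(C)C(C)(C)C)[C@@H](C)CCC=C | intermediate (not isolated)
16 | monomer: tert-butyl{[(1R,2S)-1-{4-[(2E,4R)-8-(benzyloxy)oct-2-en-4-yl]-3,5-bis(methoxymethoxy)phenyl}-2-methylhex-5-en-1-yl]oxy}dimethylsilane | C/C=C/[C@@H](CCCCOCc1ccccc1)c1c(OCOC)cc(cc1OCOC)[C@H](O[Si](C)(C)C(C)(C)C)[C@@H](C)CCC=C | intermediate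
17 | acyclic head-to-tail dimer (one C5=C6 E-olefin formed; one free propenyl and one free butenyl terminus) | C/C=C/[C@@H](CCCCOCc1ccccc1)c1c(OCOC)cc(cc1OCOC)[C@H](O[Si](C)(C)C(C)(C)C)[C@@H](C)CC/C=C/[C@@H](CCCCOCc1ccccc1)c1c(OCOC)cc(cc1OCOC)[C@H](O[Si](C)(C)C(C)(C)C)[C@@H](C)CCC=C | intermediate (not isolated)
18 | C2-symmetric (E,E)-[7.7]paracyclophane diene (C5=C6 in both bridges; arms (CH2)4OBn; C1 OTBS; four OMOM) | C[C@H]1CC/C=C/[C@@H](CCCCOCc2ccccc2)c2c(OCOC)cc(cc2OCOC)[C@H](O[Si](C)(C)C(C)(C)C)[C@@H](C)CC/C=C/[C@@H](CCCCOCc2ccccc2)c2c(OCOC)cc(cc2OCOC)[C@@H]1O[Si](C)(C)C(C)(C)C | intermediate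
19 | saturated bis(benzyl ether) macrocycle | C[C@H]1CCCC[C@@H](CCCCOCc2ccccc2)c2c(OCOC)cc(cc2OCOC)[C@H](O[Si](C)(C)C(C)(C)C)[C@@H](C)CCCC[C@@H](CCCCOCc2ccccc2)c2c(OCOC)cc(cc2OCOC)[C@@H]1O[Si](C)(C)C(C)(C)C | intermediate (not isolated)
20 | C2-symmetric saturated diol (both arms (CH2)4OH) | C[C@H]1CCCC[C@@H](CCCCO)c2c(OCOC)cc(cc2OCOC)[C@H](O[Si](C)(C)C(C)(C)C)[C@@H](C)CCCC[C@@H](CCCCO)c2c(OCOC)cc(cc2OCOC)[C@@H]1O[Si](C)(C)C(C)(C)C | intermediate
21 | hydroxy aldehyde (arm a CH2OH terminus; arm b CHO terminus) | C[C@H]1CCCC[C@@H](CCCCO)c2c(OCOC)cc(cc2OCOC)[C@H](O[Si](C)(C)C(C)(C)C)[C@@H](C)CCCC[C@@H](CCCC=O)c2c(OCOC)cc(cc2OCOC)[C@@H]1O[Si](C)(C)C(C)(C)C | intermediate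
22 | hydrazone of 21 | C[C@H]1CCCC[C@@H](CCCCO)c2c(OCOC)cc(cc2OCOC)[C@H](O[Si](C)(C)C(C)(C)C)[C@@H](C)CCCC[C@@H](CCCC=NN)c2c(OCOC)cc(cc2OCOC)[C@@H]1O[Si](C)(C)C(C)(C)C | intermediate (not isolated)
23 | dichloride alcohol (arm a CH2OH terminus; arm b CHCl2 terminus) | C[C@H]1CCCC[C@@H](CCCCO)c2c(OCOC)cc(cc2OCOC)[C@H](O[Si](C)(C)C(C)(C)C)[C@@H](C)CCCC[C@@H](CCCC(Cl)Cl)c2c(OCOC)cc(cc2OCOC)[C@@H]1O[Si](C)(C)C(C)(C)C | intermediate
24 | fully protected chloro/dichloro macrocycle | C[C@H]1CCCC[C@@H](CCCCCl)c2c(OCOC)cc(cc2OCOC)[C@H](O[Si](C)(C)C(C)(C)C)[C@@H](C)CCCC[C@@H](CCCC(Cl)Cl)c2c(OCOC)cc(cc2OCOC)[C@@H]1O[Si](C)(C)C(C)(C)C | intermediate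
25 | C1a,C1b-diol tetrakis(MOM ether) | C[C@H]1CCCC[C@@H](CCCCCl)c2c(OCOC)cc(cc2OCOC)[C@H](O)[C@@H](C)CCCC[C@@H](CCCC(Cl)Cl)c2c(OCOC)cc(cc2OCOC)[C@@H]1O | intermediate
26 | bis(N-trichloroacetylcarbamate) | C[C@H]1CCCC[C@@H](CCCCCl)c2c(OCOC)cc(cc2OCOC)[C@H](OC(=O)NC(=O)C(Cl)(Cl)Cl)[C@@H](C)CCCC[C@@H](CCCC(Cl)Cl)c2c(OCOC)cc(cc2OCOC)[C@@H]1OC(=O)NC(=O)C(Cl)(Cl)Cl | intermediate (not isolated)
27 | bis(carbamate) tetrakis(MOM ether) | C[C@H]1CCCC[C@@H](CCCCCl)c2c(OCOC)cc(cc2OCOC)[C@H](OC(N)=O)[C@@H](C)CCCC[C@@H](CCCC(Cl)Cl)c2c(OCOC)cc(cc2OCOC)[C@@H]1OC(N)=O | intermediate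
28 | CNP0310589.1 (C1a,C1b R; C2a,C2b S; C7a,C7b S) | C[C@H]1CCCC[C@@H](CCCCCl)c2c(O)cc(cc2O)[C@H](OC(N)=O)[C@@H](C)CCCC[C@@H](CCCC(Cl)Cl)c2c(O)cc(cc2O)[C@@H]1OC(N)=O | target

## Step count and risks

Total step count: 16. Longest linear sequence: 13 steps (1–4, 8–16); steps 5–7 make the picolinate in parallel.

**Step 9 (cyclodimerisation).** What may go wrong: chain growth to linear oligomers instead of ring closure, no turnover at the hindered propenyl group, or ruthenium hydride-mediated migration of the C5=C6 double bond into conjugation with the ring, which would erase C7.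

Fallback (thioether cyclodimerisation and Ramberg–Bäcklund ring contraction), setting out from 16 and returning at 19. Cleavage of both olefins of 16 (OsO4 cat., NaIO4, 2,6-lutidine, dioxane/H2O) should give the C5,C6-dialdehyde F1. Immediate NaBH4 reduction gives the C5,C6-diol F2. A Mitsunobu reaction with thioacetic acid (PPh3, DIAD, THF, −20 °C) at the less hindered C5 hydroxyl gives the thioacetate alcohol F3. Mesylation (MsCl, Et3N, CH2Cl2) of the β-branched C6 hydroxyl gives the thioacetate mesylate F4. Slow addition of F4 to K2CO3 in MeOH/THF at high dilution unmasks the thiolate, which can only pair head-to-tail with the mesylate of a second molecule, and gives the 24-membered dithia macrocycle F5. Oxidation (mCPBA, NaHCO3, CH2Cl2, 0 °C) gives the bis-sulfone F6. A Ramberg–Bäcklund reaction (CBr2F2, KOH/Al2O3, t-BuOH/CH2Cl2) contracts both C5–SO2–C6 bridges to C5=C6 and gives the macrocyclic diene F7 as an E/Z mixture. Hydrogenation of F7 over PtO2 gives 19, where the route is rejoined within step 10.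

**Step 8 (anti-SN2′ arylation).** What may go wrong: sluggish transfer of the doubly ortho-substituted aryl group from copper, competing α-attack, or erosion of the 1,3-chirality transfer.

Fallback (polarity reversal: the arm as nucleophile, the ring on the allylic electrophile), setting out from 7 and returning at 16. Aryllithium 14, made from 7 as in step 8, is quenched with DMF to give the benzaldehyde F8. Claisen–Schmidt condensation with acetone (NaOH aq) gives the (E)-enone F9. Corey–Bakshi–Shibata reduction with the (R)-methyl oxazaborolidine and BH3·SMe2 gives the (S)-allylic alcohol F10. Steglich esterification with picolinic acid gives the (S,E)-picolinate F11. 4-(Benzyloxy)butylmagnesium bromide F12 (from 9 and Mg in THF) with CuBr·SMe2 at −40 °C should then add anti-SN2′ at the aryl-bearing γ-carbon, which gives 16 with the same C7 configuration and the E-propenyl group.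

**Step 12 (CHO to CHCl2).** What may go wrong: azine formation during hydrazone preparation, incomplete chlorine transfer with vinyl chloride formation, or copper-mediated chlorination of the electron-rich rings.

Fallback (deoxygenative chlorination through oxyphosphonium intermediates instead of hydrazone oxidation), setting out from 21 and returning at 24. Treatment of 21 with the triphenyl phosphite–chlorine adduct ((PhO)3P, Cl2, Et3N, CH2Cl2, −78 °C → rt) should convert CHO into CHCl2 and CH2OH into CH2Cl in one operation. This replaces steps 12 and 13 and makes no new compound.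

Further compounds
F1 | step 9 | C5,C6-dialdehyde from cleavage of both olefins of 16 | O=C[C@@H](CCCCOCc1ccccc1)c1c(OCOC)cc(cc1OCOC)[C@H](O[Si](C)(C)C(C)(C)C)[C@@H](C)CCC=O
F2 | step 9 | C5,C6-diol | OC[C@@H](CCCCOCc1ccccc1)c1c(OCOC)cc(cc1OCOC)[C@H](O[Si](C)(C)C(C)(C)C)[C@@H](C)CCCO
F3 | step 9 | thioacetate alcohol (C5–SAc, C6–OH) | OC[C@@H](CCCCOCc1ccccc1)c1c(OCOC)cc(cc1OCOC)[C@H](O[Si](C)(C)C(C)(C)C)[C@@H](C)CCCSC(C)=O
F4 | step 9 | thioacetate mesylate (C5–SAc, C6–OMs) | CS(=O)(=O)OC[C@@H](CCCCOCc1ccccc1)c1c(OCOC)cc(cc1OCOC)[C@H](O[Si](C)(C)C(C)(C)C)[C@@H](C)CCCSC(C)=O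
F5 | step 9 | 24-membered dithia macrocycle (C5–S–C6 in both bridges) | C[C@H]1CCCSC[C@@H](CCCCOCc2ccccc2)c2c(OCOC)cc(cc2OCOC)[C@H](O[Si](C)(C)C(C)(C)C)[C@@H](C)CCCSC[C@@H](CCCCOCc2ccccc2)c2c(OCOC)cc(cc2OCOC)[C@@H]1O[Si](C)(C)C(C)(C)C
F6 | step 9 | macrocyclic bis-sulfone | C[C@H]1CCCS(=O)(=O)C[C@@H](CCCCOCc2ccccc2)c2c(OCOC)cc(cc2OCOC)[C@H](O[Si](C)(C)C(C)(C)C)[C@@H](C)CCCS(=O)(=O)C[C@@H](CCCCOCc2ccccc2)c2c(OCOC)cc(cc2OCOC)[C@@H]1O[Si](C)(C)C(C)(C)C
F7 | step 9 | macrocyclic C5=C6 diene as E/Z mixture (olefin geometry not defined) | C[C@H]1CCC=C[C@@H](CCCCOCc2ccccc2)c2c(OCOC)cc(cc2OCOC)[C@H](O[Si](C)(C)C(C)(C)C)[C@@H](C)CCC=C[C@@H](CCCCOCc2ccccc2)c2c(OCOC)cc(cc2OCOC)[C@@H]1O[Si](C)(C)C(C)(C)C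
F8 | step 8 | 4-[(1R,2S)-1-(tert-butyldimethylsilyloxy)-2-methylhex-5-en-1-yl]-2,6-bis(methoxymethoxy)benzaldehyde | O=Cc1c(OCOC)cc(cc1OCOC)[C@H](O[Si](C)(C)C(C)(C)C)[C@@H](C)CCC=C
F9 | step 8 | (E)-4-aryl-but-3-en-2-one (aryl as in F8) | CC(=O)/C=C/c1c(OCOC)cc(cc1OCOC)[C@H](O[Si](C)(C)C(C)(C)C)[C@@H](C)CCC=C
F10 | step 8 | (2S,3E)-4-aryl-but-3-en-2-ol | C[C@H](O)/C=C/c1c(OCOC)cc(cc1OCOC)[C@H](O[Si](C)(C)C(C)(C)C)[C@@H](C)CCC=C
F11 | step 8 | (2S,3E)-4-aryl-but-3-en-2-yl pyridine-2-carboxylate | C[C@H](OC(=O)c1ccccn1)/C=C/c1c(OCOC)cc(cc1OCOC)[C@H](O[Si](C)(C)C(C)(C)C)[C@@H](C)CCC=C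
F12 | step 8 | 4-(benzyloxy)butylmagnesium bromide | Br[Mg]CCCCOCc1ccccc1
F0 | step 12 | none | none
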